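**Retrosynthetic overview**
1. The target comes from its hexaacetate by one global methanolysis. No stereocentre is touched, and all-trans is also the thermodynamic C4 epimer.
2. In the hexaacetate, the furan O–C2 bond and the cyclohexene C3–C4 and C5–C6 bonds are cut together. This leads back to a ring-free o-alkynylphenol-diene and a 2'-hydroxychalcone triacetate held on an (S)-VANOL–boron template.
3. The alkynylphenol-diene comes from an E-selective allylic Wittig reaction, a Sonogashira coupling with 3-ethynylphenol, 4-O-silyl/2,6-di-O-acetyl differentiation, and mono-iodination of 2,4,6-trihydroxybenzaldehyde.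
4. The chalcone comes from a Claisen–Schmidt condensation of 2,4-dihydroxyacetophenone with 2,4-dihydroxybenzaldehyde, then triacetylation that spares the chelated OH.
5. Ring order: no ring is made before the key flask. There the furan closes first (within minutes) and the cyclohexene second.

Numbering used for the cyclohexene: C1(Me)=C2, C3 (benzofuranyl), C4 (aroyl), C5 (aryl), C6.

Assumption: a quadrant model of the spiro-borate says the (S)-VANOL chelate leaves the Cα-Si face of the chalcone open, which gives 4R,5S. This sense is to be checked by CD on the cycloadduct, and (R)-VANOL would replace it with no other change if the sign is opposite.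

**Step 1**
Reactants: 1 2,4-dihydroxyacetophenone; 2 2,4-dihydroxybenzaldehyde
Product: 3 (E)-2,2',4,4'-tetrahydroxychalcone
Conditions: KOH (60% aq), EtOH, Ar, 0 → 50 °C, 48 h; cold 2 M HCl to pH 5
Reagents that add atoms: none
Why: Claisen–Schmidt aldol condensation with E1cB dehydration, in which the acetophenone polyanion still enolises in concentrated KOH, the conjugated (E)-enone is the thermodynamic product (modest yield is normal for unprotected resorcinol partners), and stopping the quench at pH 5 avoids flavylium formation.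

**Step 2**
Reactants: 3 (E)-2,2',4,4'-tetrahydroxychalcone
Product: 4 (E)-2,4,4'-triacetoxy-2'-hydroxychalcone
Conditions: Ac2O (3.1 equiv), Et3N (3.3 equiv), THF, −10 → 0 °C
Reagents that add atoms: acetic anhydride, CC(=O)OC(C)=O
Why: Chemoselective O-acetylation, in which the three free phenols acylate at 0 °C while the 2'-OH stays free because it is locked in a hydrogen bond to the ketone, and this OH is the handle that boron needs later.

**Step 3**
Reactants: 5 2,4,6-trihydroxybenzaldehyde
Product: 6 2,4,6-trihydroxy-3-iodobenzaldehyde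
Conditions: NIS (1.0 equiv), MeCN, −20 → 0 °C, dark
Reagents that add atoms: N-iodosuccinimide, O=C1CCC(=O)N1I
Why: Electrophilic aromatic iodination, where C3 and C5 are equivalent and strongly activated, so one equivalent of NIS at low temperature gives a single mono-iodide.

**Step 4**
Reactants: 6 2,4,6-trihydroxy-3-iodobenzaldehyde
Product: 8 2,6-diacetoxy-4-(tert-butyldimethylsilyloxy)-3-iodobenzaldehyde, via 4-O-TBS iodoaldehyde 7 (not isolated)
Conditions: TBSCl (1.05 equiv), Et3N (1.05 equiv), CH2Cl2/DMF, −20 → 0 °C; then Ac2O (2.5 equiv), Et3N (3 equiv), 0 °C → rt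
Reagents that add atoms: TBSCl, CC(C)(C)[Si](C)(C)Cl; acetic anhydride, CC(=O)OC(C)=O
Why: Acidity-controlled selective silylation followed by acetylation in the same flask, in which one equivalent of Et3N ionises only the vinylogous-acid 4-OH (para to CHO, ortho to I), that oxygen takes the silyl group, and the two formyl-flanking OH groups are then capped as acetates, which fixes the oxygen that can later close the furan.

**Step 5**
Reactants: 8 2,6-diacetoxy-4-(tert-butyldimethylsilyloxy)-3-iodobenzaldehyde; 9 3-ethynylphenol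
Product: 11 2,6-diacetoxy-3-[(3-acetoxyphenyl)ethynyl]-4-(tert-butyldimethylsilyloxy)benzaldehyde, via 3-ethynylphenyl acetate 10 (not isolated)
Conditions: 9, Ac2O (1.05 equiv), Et3N, THF, rt, 45 min; then 8, PdCl2(PPh3)2 (3 mol %), CuI (5 mol %), degassed, 40 °C
Reagents that add atoms: acetic anhydride, CC(=O)OC(C)=O
Why: Sonogashira coupling, in which the phenol of 9 is masked first so that no phenoxide can shuffle acetyl groups, and no heteroannulation can occur at this stage because both oxygens next to the new alkyne are blocked.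

**Step 6**
Reactants: 11 2,6-diacetoxy-3-[(3-acetoxyphenyl)ethynyl]-4-(tert-butyldimethylsilyloxy)benzaldehyde
Product: 13 3-{[2,4-diacetoxy-6-hydroxy-3-((1E)-3-methylbuta-1,3-dien-1-yl)phenyl]ethynyl}phenyl acetate, via TBS-protected diene 12 (not isolated)
Conditions: Bu3P, methallyl chloride, MeCN, 60 °C, evaporate; KOtBu (0.95 equiv vs salt), THF, 0 °C; 11 (ylide 1.05 equiv), −78 → 0 °C; then Et3N·3HF, rt, 2 h
Reagents that add atoms: 3-chloro-2-methylprop-1-ene (methallyl chloride), C=C(C)CCl
Why: Wittig olefination with an allylic tributylphosphonium ylide, which is E-selective for semistabilised ylides and passes through an oxaphosphetane rather than a free alkoxide (so the flanking acetates do not migrate at −78 °C), followed by fluoride cleavage of the aryl silyl ether under slightly acidic conditions that leave aryl acetates alone.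

**Step 7**
Reactants: 13 3-{[2,4-diacetoxy-6-hydroxy-3-((1E)-3-methylbuta-1,3-dien-1-yl)phenyl]ethynyl}phenyl acetate; 4 (E)-2,4,4'-triacetoxy-2'-hydroxychalcone
Product: 17 (3R,4R,5S)-all-trans cycloadduct hexaacetate (free 2'-OH), via boron chelate of chalcone 14 (not isolated), via benzofuranyl diene 15 (not isolated), via boron-bound adduct 16 (not isolated)
Conditions: flask A: (S)-VANOL, BH3·THF, AcOH (1.6 equiv each), THF, rt, evaporate; 4 (1.3 equiv), THF, rt, evaporate; PhCF3, 5 Å MS. Flask B: 13, Ph3PAuNTf2 (2 mol %), PhCF3, rt, 30 min. Cannulate B into A, rt → 40 °C, 48 h; aq. work-up, chromatography (VANOL recovered)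
Reagents that add atoms: none
Why: Proposed new method: an orthogonal relay of two known reaction types, the gold(I)-catalysed 5-endo-dig hydroalkoxylation of an o-alkynylphenol and the Kelly-type chiral-borate-promoted Diels–Alder reaction of a 2'-hydroxychalcone, in which only the free OH of 13 can attack the Au-activated alkyne (the other flanking oxygen is an acetate), the cycloisomerisation is neutral and leaves neither by-product nor free phenol to disturb the coordinatively saturated chelate 14, and the LUMO-lowered s-cis enone of 14 then adds the (E)-diene 15 suprafacially at its open Cα-Si face through the exo transition state (the twisted 2,6-diacetoxyaryl group avoids the ligand wall), which sets C3, C4 and C5 together as all-trans (3R,4R,5S).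

**Step 8**
Reactants: 17 (3R,4R,5S)-all-trans cycloadduct hexaacetate
Product: 18 CNP0221531.1
Conditions: K2CO3 (8 equiv), MeOH/THF, Ar, 0 °C → rt, 2 h; 1 M HCl to pH 4–5
Reagents that add atoms: none
Why: Zemplén-type base-mediated transesterification of six aryl acetates, where C3 and C5 are not acidic and C4 (alpha to the ketone) already has the more stable all-equatorial all-trans configuration, so base cannot erode the stereochemistry.

**Compound list**
1 | 2,4-dihydroxyacetophenone | CC(=O)c1ccc(O)cc1O | starting material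
2 | 2,4-dihydroxybenzaldehyde | O=Cc1ccc(O)cc1O | starting material
3 | (E)-2,2',4,4'-tetrahydroxychalcone | O=C(/C=C/c1ccc(O)cc1O)c1ccc(O)cc1O | intermediate
4 | (E)-2,4,4'-triacetoxy-2'-hydroxychalcone | CC(=O)Oc1ccc(/C=C/C(=O)c2ccc(OC(C)=O)cc2O)c(OC(C)=O)c1 | intermediate
5 | 2,4,6-trihydroxybenzaldehyde | O=Cc1c(O)cc(O)cc1O | starting material
6 | 2,4,6-trihydroxy-3-iodobenzaldehyde | O=Cc1c(O)cc(O)c(I)c1O | intermediate
7 | 4-(tert-butyldimethylsilyloxy)-2,6-dihydroxy-3-iodobenzaldehyde (not isolated) | O=Cc1c(O)cc(O[Si](C)(C)C(C)(C)C)c(I)c1O | intermediate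
8 | 2,6-diacetoxy-4-(tert-butyldimethylsilyloxy)-3-iodobenzaldehyde | CC(=O)Oc1cc(O[Si](C)(C)C(C)(C)C)c(I)c(OC(C)=O)c1C=O | intermediate
9 | 3-ethynylphenol | C#Cc1cccc(O)c1 | starting material
10 | 3-ethynylphenyl acetate (not isolated) | C#Cc1cccc(OC(C)=O)c1 | intermediate
11 | 2,6-diacetoxy-3-[(3-acetoxyphenyl)ethynyl]-4-(tert-butyldimethylsilyloxy)benzaldehyde | CC(=O)Oc1cccc(C#Cc2c(O[Si](C)(C)C(C)(C)C)cc(OC(C)=O)c(C=O)c2OC(C)=O)c1 | intermediate
12 | TBS ether of 13, (E)-diene (not isolated) | CC(=O)Oc1cccc(C#Cc2c(O[Si](C)(C)C(C)(C)C)cc(OC(C)=O)c(/C=C/C(C)=C)c2OC(C)=O)c1 | intermediate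
13 | 3-{[2,4-diacetoxy-6-hydroxy-3-((1E)-3-methylbuta-1,3-dien-1-yl)phenyl]ethynyl}phenyl acetate | CC(=O)Oc1cccc(C#Cc2c(O)cc(OC(C)=O)c(/C=C/C(C)=C)c2OC(C)=O)c1 | intermediate
14 | spiro-borate chelate of 4 (2'-O and C=O on boron) carrying (S)-VANOL; the axis is not encodable in SMILES (not isolated) | CC(=O)Oc1ccc(/C=C/C2=[O+][B-]3(Oc4cc(OC(C)=O)ccc24)Oc2c(c(-c4ccccc4)cc4ccccc24)-c2c(O3)c3ccccc3cc2-c2ccccc2)c(OC(C)=O)c1 | intermediate
15 | 4,6-diacetoxy-2-(3-acetoxyphenyl)-5-[(1E)-3-methylbuta-1,3-dien-1-yl]benzofuran (not isolated) | CC(=O)Oc1cccc(-c2cc3c(OC(C)=O)c(/C=C/C(C)=C)c(OC(C)=O)cc3o2)c1 | intermediate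
16 | (S)-VANOL spiro-borate chelate of 17 (not isolated) | CC1=C[C@@H](c2c(OC(C)=O)cc3oc(-c4cccc(OC(C)=O)c4)cc3c2OC(C)=O)[C@H](C2=[O+][B-]3(Oc4cc(OC(C)=O)ccc24)Oc2c(c(-c4ccccc4)cc4ccccc24)-c2c(O3)c3ccccc3cc2-c2ccccc2)[C@@H](c2ccc(OC(C)=O)cc2OC(C)=O)C1 | intermediate
17 | (3R,4R,5S)-all-trans adduct: C3 4,6-diacetoxy-2-(3-acetoxyphenyl)benzofuran-5-yl, C4 4-acetoxy-2-hydroxybenzoyl, C5 2,4-diacetoxyphenyl, C1 methyl | CC1=C[C@@H](c2c(OC(C)=O)cc3oc(-c4cccc(OC(C)=O)c4)cc3c2OC(C)=O)[C@H](C(=O)c2ccc(OC(C)=O)cc2O)[C@@H](c2ccc(OC(C)=O)cc2OC(C)=O)C1 | intermediate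
18 | CNP0221531.1, (3R,4R,5S)-all-trans | CC1=C[C@@H](c2c(O)cc3oc(-c4cccc(O)c4)cc3c2O)[C@H](C(=O)c2ccc(O)cc2O)[C@@H](c2ccc(O)cc2O)C1 | target

**Step count and risks**
Total step count: 8. Longest linear sequence: 6 (steps 3 to 8).

Step 7 is the most likely to fail, through gold residues or traces of phenol upsetting the borate, or through insufficient exo:endo ratio or ee. The fallback separates the two ring closures and takes the absolute configuration from resolution instead of from the boron template. It sets out from 13. The furan is closed alone (AgOTf 5 mol %, CH2Cl2, rt) and 15 is isolated. Compound 15 is then combined with 4 over silica-supported silver nanoparticles (CH2Cl2, 50 °C). The racemic all-trans hexaacetate F1 is separated from the endo isomer by chromatography and resolved by preparative chiral SFC. The (3R,4R,5S) enantiomer is 17, where the route is rejoined.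

Step 6 is the second risk, because the basic ylide may attack or enolise the flanking aryl acetates. The fallback builds the diene in two non-basic C–C events. It sets out from 11. The neutral stabilised ylide 1-(triphenylphosphoranylidene)propan-2-one (toluene, 60 °C) gives the (E)-enone F2. Its ketone is then methylenated chemoselectively over the esters with the Lombardo reagent (Zn, CH2Br2, TiCl4, THF/CH2Cl2, 0 °C). This gives 12, where the route is rejoined before the fluoride treatment.

Step 4 is the third risk, because mono-silylation may not discriminate the 4-OH from the 6-OH. The fallback reaches the same O-pattern by selective deprotection instead of selective protection. It sets out from 6. Peracetylation (Ac2O, pyridine) gives the 2,4,6-triacetoxy-3-iodobenzaldehyde F3. Thiolysis with PhSH (1 equiv) and catalytic imidazole in NMP at 0 °C removes only the acetate para to the formyl group, the best phenoxide leaving group, and gives the 2,6-diacetoxy-4-hydroxy-3-iodobenzaldehyde F4. TBSCl/imidazole then gives 8, where the route is rejoined.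

**Further compounds**
F1 | step 7 | racemic all-trans hexaacetate (17 plus its enantiomer) | CC1=C[C@@H](c2c(OC(C)=O)cc3oc(-c4cccc(OC(C)=O)c4)cc3c2OC(C)=O)[C@H](C(=O)c2ccc(OC(C)=O)cc2O)[C@@H](c2ccc(OC(C)=O)cc2OC(C)=O)C1.CC1=C[C@H](c2c(OC(C)=O)cc3oc(-c4cccc(OC(C)=O)c4)cc3c2OC(C)=O)[C@@H](C(=O)c2ccc(OC(C)=O)cc2O)[C@H](c2ccc(OC(C)=O)cc2OC(C)=O)C1
F2 | step 6 | (E)-4-{2,6-diacetoxy-3-[(3-acetoxyphenyl)ethynyl]-4-(tert-butyldimethylsilyloxy)phenyl}but-3-en-2-one | CC(=O)/C=C/c1c(OC(C)=O)cc(O[Si](C)(C)C(C)(C)C)c(C#Cc2cccc(OC(C)=O)c2)c1OC(C)=O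
F3 | step 4 | 2,4,6-triacetoxy-3-iodobenzaldehyde | CC(=O)Oc1cc(OC(C)=O)c(I)c(OC(C)=O)c1C=O
F4 | step 4 | 2,6-diacetoxy-4-hydroxy-3-iodobenzaldehyde | CC(=O)Oc1cc(O)c(I)c(OC(C)=O)c1C=O
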